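**Retrosynthetic overview**
1. Target ⇒ ten-membered 5(16),6-diene C19 acid: one Pd(OCOCF3)2-catalysed 1,4-oxidation makes the C7–O (lactone) and C16–O bonds and the 5Z alkene (lactone ring formed last).
2. Diene acid ⇒ acyclic enyne (C5≡C6 alkyne, C7 vinyl): ethylene enyne metathesis, then ring-closing metathesis (ten-membered ring formed third).
3. Enyne ⇒ ring A aldehyde + 4-(trimethylsilyl)but-3-yn-2-one (catalytic aldol, anti reduction: C2, C4) and α-hydroxy vinyl ketone + propanoate Reformatsky reagent (C8, C17).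
4. C9–C10 by Eschenmoser–Claisen rearrangement of a Wharton-transposed allylic alcohol; C9–O by enolate oxidation; 11,12-oxirane by hydroxyl-directed epoxidation (formed second).
5. Ring A (first ring, chiral pool) ⇒ (S)-carvone: hydroxymethylation/methylation (C1) and Criegee exchange of isopropenyl for oxygen (C14).

Assumption: briarane numbering is used throughout (ring A = C1, C10–C14; Me-15 on C1, Me-20 on C11, C16 on C5, C17/Me-18/C19 = lactone arm; carvone C1/C2/C3/C4/C5/C6 = briarane C10/C11/C12/C13/C14/C1). The target is read from the SMILES as 1S,2R,4R,5Z,7S,8S,9R,10S,11R,12S,14S,17R. TBS = tert-butyldimethylsilyl.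

**Step 1**
Reactants: 1 (S)-(+)-carvone
Product: 3 (5S,6S)-6-[(tert-butyldimethylsilyloxy)methyl]carvone (CH2OTBS trans to isopropenyl), via lithium aldolate 2 (not isolated)
Conditions: LiN(iPr)2, THF, −78 °C; CH2O (gas, cracked paraformaldehyde), −78 °C; then TBSOTf, −78 → 0 °C
Reagents that add atoms: formaldehyde C=O; tert-butyldimethylsilyl trifluoromethanesulfonate CC(C)(C)[Si](C)(C)OS(=O)(=O)C(F)(F)F
Why: The kinetic α′-lithium enolate undergoes aldol addition to monomeric formaldehyde anti to the isopropenyl group and the aldolate is O-silylated in the same flask; the new C1 centre is re-enolised in step 2, so its configuration does not matter.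

**Step 2**
Reactants: 3 (5S,6S)-6-[(tert-butyldimethylsilyloxy)methyl]carvone
Product: 4 (5R,6R)-6-[(tert-butyldimethylsilyloxy)methyl]-6-methylcarvone (Me-15 trans and CH2OTBS cis to isopropenyl)
Conditions: LiN(iPr)2, THF/DMPU, −78 °C; MeI, −78 → −30 °C
Reagents that add atoms: iodomethane CI
Why: Enolate alkylation in which MeI approaches the α′-enolate anti to the adjacent isopropenyl group, which sets the quaternary C1 with the C2 arm cis to the C14 substituent.

**Step 3**
Reactants: 4 (5R,6R)-6-[(tert-butyldimethylsilyloxy)methyl]-6-methylcarvone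
Product: 5 epoxy ketone of 4 (11,12-oxirane trans to isopropenyl; cis to Me-15)
Conditions: 30% H2O2, NaOH (0.3 equiv), MeOH, 0 °C
Reagents that add atoms: hydrogen peroxide OO
Why: Weitz–Scheffer nucleophilic epoxidation in which hydroperoxide adds axially to C12 anti to the C14 isopropenyl group, as with carvone itself, while the isolated isopropenyl alkene is inert.

**Step 4**
Reactants: 5 epoxy ketone of 4
Product: 7 14-acetoxy epoxy ketone (isopropenyl of 5 replaced by OAc with retention), via methoxy hydroperoxide 6 (not isolated)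
Conditions: O3, CH2Cl2/MeOH, −78 °C; then Ac2O, Et3N, DMAP, CH2Cl2, 0 → 40 °C
Reagents that add atoms: ozone [O-][O+]=O; methanol CO
Why: Ozonolysis in methanol gives the α-methoxy hydroperoxide, whose peracetate undergoes Criegee rearrangement with migration of C14 from carbon to oxygen with retention (sets the C14–O centre); the ketone has no α-hydrogen, so no β-elimination is possible.

**Step 5**
Reactants: 7 14-acetoxy epoxy ketone
Product: 9 14-acetoxy allylic alcohol (C10=C11; 12-OH cis to Me-15 and trans to 14-OAc), via epoxy hydrazone 8 (not isolated)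
Conditions: N2H4·H2O (5 equiv), AcOH (5 equiv), MeOH, 25 → 45 °C
Reagents that add atoms: none
Why: Wharton transposition in which the epoxy hydrazone loses N2 and opens the oxirane, so the C12–O bond stays on the face of the former epoxide; buffered hydrazinium acetate spares the hindered acetate.

**Step 6**
Reactants: 9 14-acetoxy allylic alcohol
Product: 12 14-hydroxy C8 dimethylamide (C10–C9H2–C8(=O)NMe2 cis to Me-15; C11=C12), via ketene N,O-acetal 10 (not isolated), via acetoxy amide 11 (not isolated)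
Conditions: MeC(OMe)2NMe2 (5 equiv), xylene, 140 °C; cool, then K2CO3, MeOH, 25 °C
Reagents that add atoms: N,N-dimethylacetamide dimethyl acetal COC(C)(OC)N(C)C
Why: Eschenmoser–Claisen rearrangement in which the ketene N,O-acetal on the pseudoaxial C12 oxygen delivers carbon suprafacially to C10 (sets C10 and moves the alkene to C11=C12), followed by methanolysis of the acetate, which is safe now that no ketone remains.

**Step 7**
Reactants: 12 14-hydroxy C8 dimethylamide
Product: 13 14-O-TBS C8 dimethylamide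
Conditions: TBSOTf, 2,6-lutidine, CH2Cl2, 0 °C
Reagents that add atoms: tert-butyldimethylsilyl trifluoromethanesulfonate CC(C)(C)[Si](C)(C)OS(=O)(=O)C(F)(F)F
Why: Silylation of the hindered secondary alcohol masks the C14 hydroxyl so that only the C9 hydroxyl can direct the epoxidation in step 9.

**Step 8**
Reactants: 13 14-O-TBS C8 dimethylamide
Product: 14 (9R)-9-hydroxy C8 dimethylamide
Conditions: LiN(iPr)2, THF, −78 °C; then 2-(phenylsulfonyl)-3-phenyloxaziridine, −78 °C; NH4Cl quench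
Reagents that add atoms: 2-(phenylsulfonyl)-3-phenyloxaziridine O=S(=O)(N1OC1c1ccccc1)c1ccccc1
Why: Davis α-hydroxylation in which allylic 1,3-strain holds H10 in the plane of the amide enolate, so oxygen is delivered to the C9 face opposite the quaternary C1, giving 9R.

**Step 9**
Reactants: 14 (9R)-9-hydroxy C8 dimethylamide
Product: 15 (9R)-9-hydroxy-11,12-epoxy C8 dimethylamide (oxirane cis to Me-15 and to the C10 side chain)
Conditions: VO(acac)2 (5 mol %), t-BuOOH, CH2Cl2, 0 → 25 °C
Reagents that add atoms: tert-butyl hydroperoxide CC(C)(C)OO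
Why: Hydroxyl-directed VO(acac)2-catalysed epoxidation in which the homoallylic C9 alkoxide delivers the peroxide to the face of C11=C12 that carries the C10 side chain (sets C11 and C12).

**Step 10**
Reactants: 15 (9R)-9-hydroxy-11,12-epoxy C8 dimethylamide
Product: 16 (9R)-9-hydroxy-11,12-epoxy C8 vinyl ketone
Conditions: CH2=CHMgBr (3.5 equiv), THF, −20 → 0 °C; AcOH quench at −78 °C
Reagents that add atoms: vinylmagnesium bromide C=C[Mg]Br
Why: Acyl substitution of the tertiary amide through an alkoxide-chelated tetrahedral intermediate that collapses to the ketone only on the cold acidic quench, so over-addition and amine conjugate addition are avoided.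

**Step 11**
Reactants: 17 2-bromopropanoyl bromide; 18 2-(trimethylsilyl)ethanol
Product: 19 2-(trimethylsilyl)ethyl 2-bromopropanoate (racemic)
Conditions: pyridine, CH2Cl2, 0 °C
Reagents that add atoms: none
Why: Simple esterification of an acid bromide with a primary alcohol.

**Step 12**
Reactants: 16 (9R)-9-hydroxy-11,12-epoxy C8 vinyl ketone; 19 2-(trimethylsilyl)ethyl 2-bromopropanoate
Product: 21 8,9-diol C19 2-(trimethylsilyl)ethyl ester (tertiary 8-OH; C7 vinyl; target configuration at C8 C9 C17), via Reformatsky reagent 20 (not isolated)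
Conditions: Zn (TMSCl-activated), 19, THF, 40 °C to give BrZnCH(CH3)CO2CH2CH2SiMe3 (3 equiv); then 16, THF, −20 → 0 °C
Reagents that add atoms: none
Why: Reformatsky reaction in which the 9-OH, as its zinc alkoxide, chelates the ketone (Cram chelate) so the enolate adds 1,2 to the face anti to C10 (sets C8), through a chair with the vinyl group equatorial and the enolate methyl anti to it (8,17-anti, sets C17).

**Step 13**
Reactants: 21 8,9-diol C19 2-(trimethylsilyl)ethyl ester
Product: 22 9-O-acetyl derivative of 21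
Conditions: Ac2O, pyridine, DMAP (0.1 equiv), CH2Cl2, 0 °C, on the crude adduct
Reagents that add atoms: acetic anhydride CC(=O)OC(C)=O
Why: Acylation of the secondary 9-OH, to which the tertiary 8-OH is inert; acetylating at once also blocks translactonisation of the ester onto O9.

**Step 14**
Reactants: 22 9-O-acetyl derivative of 21
Product: 23 C2 primary alcohol (primary silyl ether of 22 removed)
Conditions: HF·pyridine, pyridine, THF, 0 °C
Reagents that add atoms: none
Why: Buffered HF·pyridine cleaves the primary silyl ether much faster than the hindered secondary one at C14.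

**Step 15**
Reactants: 23 C2 primary alcohol
Product: 24 C2 aldehyde
Conditions: Dess–Martin periodinane, NaHCO3, CH2Cl2, 0 → 25 °C
Reagents that add atoms: none
Why: Dess–Martin oxidation of the neopentyl primary alcohol; the tertiary 8-OH cannot be oxidised.

**Step 16**
Reactants: 24 C2 aldehyde; 25 4-(trimethylsilyl)but-3-yn-2-one
Product: 26 (2R)-2-hydroxy-4-oxo-5-ynyl aldol adduct (C6 silyl alkyne)
Conditions: (S,S)-ProPhenol (20 mol %), Et2Zn (40 mol %), 4 Å MS, THF, 0 → 25 °C, 25 (5 equiv)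
Reagents that add atoms: none
Why: Trost dinuclear zinc–ProPhenol direct aldol reaction of a methyl ynone, with catalyst control over the face of the hindered aldehyde (the ligand enantiomer is chosen for 2R; its antipode gives the C2 epimer).

**Step 17**
Reactants: 26 (2R)-2-hydroxy-4-oxo-5-ynyl aldol adduct
Product: 27 (2R,4R)-2,4-anti-diol
Conditions: Me4NBH(OAc)3, MeCN/AcOH, −30 °C
Reagents that add atoms: none
Why: Evans–Saksena reduction in which the borohydride bound to the C2 oxygen delivers hydride intramolecularly through a chair to give the 1,3-anti diol (sets C4).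

**Step 18**
Reactants: 27 (2R,4R)-2,4-anti-diol
Product: 28 2,4,14-triol C19 acid (terminal C5≡C6 alkyne)
Conditions: Bu4NF (8 equiv), THF, 0 → 40 °C; NH4Cl work-up
Reagents that add atoms: none
Why: Fluoride removes the C14 silyl ether and the alkynyl silyl group and fragments the 2-(trimethylsilyl)ethyl ester (loss of ethylene) in one operation.

**Step 19**
Reactants: 28 2,4,14-triol C19 acid
Product: 30 2,4,9,14-tetraacetate C19 acid (acyclic enyne), via mixed anhydride 29 (not isolated)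
Conditions: Ac2O, pyridine, DMAP (0.2 equiv), CH2Cl2, 25 °C; then NaHCO3, THF/H2O
Reagents that add atoms: acetic anhydride CC(=O)OC(C)=O
Why: Acetylation of the three secondary hydroxyls, to which the tertiary 8-OH is inert; the mixed anhydride at C19 is hydrolysed in the bicarbonate work-up.

**Step 20**
Reactants: 30 2,4,9,14-tetraacetate C19 acid
Product: 32 ten-membered 5(16),6Z-diene C19 acid, via triene acid 31 (not isolated)
Conditions: second-generation Grubbs catalyst (10 mol %), ethylene (1 atm), CH2Cl2, 25 °C; then Ar purge, toluene, 1 mM, 80 °C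
Reagents that add atoms: ethylene C=C
Why: Enyne cross-metathesis of the propargylic acetate with ethylene gives the 2-substituted butadiene, whose vinyl terminus then undergoes ring-closing metathesis onto the C7 vinyl group (free allylic hydroxyl assists); the cis C6=C7 bond is expected as the less strained isomer.

**Step 21**
Reactants: 32 ten-membered 5(16),6Z-diene C19 acid
Product: 34 target CNP0104124.1, via 16-O-trifluoroacetate 33 (not isolated)
Conditions: Pd(OCOCF3)2 (10 mol %), 1,4-benzoquinone (2 equiv), NaOCOCF3 (3 equiv), acetone/(CF3)2CHOH 9:1, 0 → 25 °C; then NaHCO3, MeOH/H2O, 0 °C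
Reagents that add atoms: sodium trifluoroacetate [Na+].[O-]C(=O)C(F)(F)F
Why: Proposed new method: divalent palladium binds C6=C7 and the C19 carboxylate adds anti and 5-exo to C7 on the only face it can reach while the ring keeps C9 anti to C6 (trans-fused lactone, 7S), the σ-alkyl becomes the syn π-allyl over C6–C5–C16 (C4 and C7 cis, hence 5Z), benzoquinone-activated attack of trifluoroacetate at the unhindered C16 terminus gives an ester that bicarbonate cleaves selectively to the free C16 alcohol, and benzoquinone returns the zerovalent metal to the divalent state; the closest known reaction type is the Bäckvall 1,4-acetoxy-lactonisation of cyclic 1,3-dienyl acetic acids, which has not been shown on a semicyclic diene in a medium ring or with a trifluoroacetate relay to a free alcohol.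

**Compound list**
1 | (S)-(+)-carvone | CC(=C)[C@H]1CC=C(C)C(=O)C1 | starting material
2 | lithium alkoxide of (5S,6S)-6-(hydroxymethyl)carvone (not isolated) | CC(=C)[C@H]1CC=C(C)C(=O)[C@@H]1C[O-].[Li+] | intermediate
3 | (5S,6S)-6-[(tert-butyldimethylsilyloxy)methyl]carvone, CH2OTBS trans to isopropenyl | CC(=C)[C@H]1CC=C(C)C(=O)[C@@H]1CO[Si](C)(C)C(C)(C)C | intermediate
4 | (5R,6R)-6-[(tert-butyldimethylsilyloxy)methyl]-6-methylcarvone, CH2OTBS cis to isopropenyl | CC(=C)[C@H]1CC=C(C)C(=O)[C@@]1(C)CO[Si](C)(C)C(C)(C)C | intermediate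
5 | epoxy ketone of 4, 11,12-oxirane trans to isopropenyl and cis to Me-15 | CC(=C)[C@H]1C[C@@H]2O[C@]2(C)C(=O)[C@@]1(C)CO[Si](C)(C)C(C)(C)C | intermediate
6 | α-methoxy hydroperoxide from ozonolysis of 5 (not isolated; perketal carbon unassigned) | COC(C)(OO)[C@H]1C[C@@H]2O[C@]2(C)C(=O)[C@@]1(C)CO[Si](C)(C)C(C)(C)C | intermediate
7 | 14-acetoxy epoxy ketone | CC(=O)O[C@H]1C[C@@H]2O[C@]2(C)C(=O)[C@@]1(C)CO[Si](C)(C)C(C)(C)C | intermediate
8 | epoxy hydrazone of 7 (not isolated) | CC(=O)O[C@H]1C[C@@H]2O[C@]2(C)C(=NN)[C@@]1(C)CO[Si](C)(C)C(C)(C)C | intermediate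
9 | 14-acetoxy allylic alcohol, C10=C11, 12-OH cis to Me-15 | CC(=O)O[C@H]1C[C@H](O)C(C)=C[C@@]1(C)CO[Si](C)(C)C(C)(C)C | intermediate
10 | ketene N,O-acetal of 9 (not isolated) | CC(=O)O[C@H]1C[C@H](OC(=C)N(C)C)C(C)=C[C@@]1(C)CO[Si](C)(C)C(C)(C)C | intermediate
11 | 14-acetoxy C8 dimethylamide (not isolated) | CC(=O)O[C@H]1CC=C(C)[C@H](CC(=O)N(C)C)[C@@]1(C)CO[Si](C)(C)C(C)(C)C | intermediate
12 | 14-hydroxy C8 dimethylamide, side chain on C10 cis to Me-15 | O[C@H]1CC=C(C)[C@H](CC(=O)N(C)C)[C@@]1(C)CO[Si](C)(C)C(C)(C)C | intermediate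
13 | 14-O-TBS C8 dimethylamide | CC(C)(C)[Si](C)(C)O[C@H]1CC=C(C)[C@H](CC(=O)N(C)C)[C@@]1(C)CO[Si](C)(C)C(C)(C)C | intermediate
14 | (9R)-9-hydroxy C8 dimethylamide | CC(C)(C)[Si](C)(C)O[C@H]1CC=C(C)[C@H]([C@@H](O)C(=O)N(C)C)[C@@]1(C)CO[Si](C)(C)C(C)(C)C | intermediate
15 | (9R)-9-hydroxy-11,12-epoxy C8 dimethylamide | CC(C)(C)[Si](C)(C)O[C@H]1C[C@@H]2O[C@]2(C)[C@H]([C@@H](O)C(=O)N(C)C)[C@@]1(C)CO[Si](C)(C)C(C)(C)C | intermediate
16 | (9R)-9-hydroxy-11,12-epoxy C8 vinyl ketone | CC(C)(C)[Si](C)(C)O[C@H]1C[C@@H]2O[C@]2(C)[C@H]([C@@H](O)C(=O)C=C)[C@@]1(C)CO[Si](C)(C)C(C)(C)C | intermediate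
17 | 2-bromopropanoyl bromide | CC(Br)C(=O)Br | starting material
18 | 2-(trimethylsilyl)ethanol | C[Si](C)(C)CCO | starting material
19 | 2-(trimethylsilyl)ethyl 2-bromopropanoate (racemic) | CC(Br)C(=O)OCC[Si](C)(C)C | intermediate
20 | bromozinc Reformatsky reagent of 19 (not isolated) | CC([Zn]Br)C(=O)OCC[Si](C)(C)C | intermediate
21 | 8,9-diol C19 2-(trimethylsilyl)ethyl ester, target configuration at C8, C9, C17 | CC(C)(C)[Si](C)(C)O[C@H]1C[C@@H]2O[C@]2(C)[C@H]([C@@H](O)[C@@](O)(C=C)[C@@H](C)C(=O)OCC[Si](C)(C)C)[C@@]1(C)CO[Si](C)(C)C(C)(C)C | intermediate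
22 | 9-O-acetyl derivative of 21 | CC(C)(C)[Si](C)(C)O[C@H]1C[C@@H]2O[C@]2(C)[C@H]([C@@H](OC(C)=O)[C@@](O)(C=C)[C@@H](C)C(=O)OCC[Si](C)(C)C)[C@@]1(C)CO[Si](C)(C)C(C)(C)C | intermediate
23 | C2 primary alcohol | CC(C)(C)[Si](C)(C)O[C@H]1C[C@@H]2O[C@]2(C)[C@H]([C@@H](OC(C)=O)[C@@](O)(C=C)[C@@H](C)C(=O)OCC[Si](C)(C)C)[C@@]1(C)CO | intermediate
24 | C2 aldehyde | CC(C)(C)[Si](C)(C)O[C@H]1C[C@@H]2O[C@]2(C)[C@H]([C@@H](OC(C)=O)[C@@](O)(C=C)[C@@H](C)C(=O)OCC[Si](C)(C)C)[C@@]1(C)C=O | intermediate
25 | 4-(trimethylsilyl)but-3-yn-2-one | CC(=O)C#C[Si](C)(C)C | starting material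
26 | (2R)-2-hydroxy-4-oxo-5-ynyl aldol adduct | CC(C)(C)[Si](C)(C)O[C@H]1C[C@@H]2O[C@]2(C)[C@H]([C@@H](OC(C)=O)[C@@](O)(C=C)[C@@H](C)C(=O)OCC[Si](C)(C)C)[C@@]1(C)[C@H](O)CC(=O)C#C[Si](C)(C)C | intermediate
27 | (2R,4R)-2,4-anti-diol | CC(C)(C)[Si](C)(C)O[C@H]1C[C@@H]2O[C@]2(C)[C@H]([C@@H](OC(C)=O)[C@@](O)(C=C)[C@@H](C)C(=O)OCC[Si](C)(C)C)[C@@]1(C)[C@H](O)C[C@@H](O)C#C[Si](C)(C)C | intermediate
28 | 2,4,14-triol C19 acid with terminal C5≡C6 alkyne | O[C@H]1C[C@@H]2O[C@]2(C)[C@H]([C@@H](OC(C)=O)[C@@](O)(C=C)[C@@H](C)C(=O)O)[C@@]1(C)[C@H](O)C[C@@H](O)C#C | intermediate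
29 | mixed acetic C19 anhydride of 30 (not isolated) | CC(=O)O[C@H]1C[C@@H]2O[C@]2(C)[C@H]([C@@H](OC(C)=O)[C@@](O)(C=C)[C@@H](C)C(=O)OC(C)=O)[C@@]1(C)[C@H](OC(C)=O)C[C@@H](OC(C)=O)C#C | intermediate
30 | 2,4,9,14-tetraacetate C19 acid (acyclic enyne) | CC(=O)O[C@H]1C[C@@H]2O[C@]2(C)[C@H]([C@@H](OC(C)=O)[C@@](O)(C=C)[C@@H](C)C(=O)O)[C@@]1(C)[C@H](OC(C)=O)C[C@@H](OC(C)=O)C#C | intermediate
31 | triene acid, C5(=C16H2)–C6H=CH2 (not isolated) | CC(=O)O[C@H]1C[C@@H]2O[C@]2(C)[C@H]([C@@H](OC(C)=O)[C@@](O)(C=C)[C@@H](C)C(=O)O)[C@@]1(C)[C@H](OC(C)=O)C[C@@H](OC(C)=O)C(=C)C=C | intermediate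
32 | ten-membered 5(16),6Z-diene C19 acid | CC(=O)O[C@H]1C[C@@H]2O[C@]2(C)[C@@H]2[C@@H](OC(C)=O)[C@](O)([C@@H](C)C(=O)O)/C=C\C(=C)[C@H](OC(C)=O)C[C@@H](OC(C)=O)[C@@]12C | intermediate
33 | 16-O-trifluoroacetyl derivative of 34 (not isolated) | CC(=O)O[C@H]1C[C@@H]2O[C@]2(C)[C@@H]2[C@@H](OC(C)=O)[C@@]3(O)[C@H](/C=C(/COC(=O)C(F)(F)F)[C@H](OC(C)=O)C[C@@H](OC(C)=O)[C@@]12C)OC(=O)[C@@H]3C | intermediate
34 | CNP0104124.1 | CC(=O)O[C@H]1C[C@@H]2O[C@]2(C)[C@@H]2[C@@H](OC(C)=O)[C@@]3(O)[C@H](/C=C(/CO)[C@H](OC(C)=O)C[C@@H](OC(C)=O)[C@@]12C)OC(=O)[C@@H]3C | target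

**Step count and risks**
Total step count: 21. Longest linear sequence: 20 (steps 1–10 and 12–21, from (S)-carvone).

The three steps most likely to fail:

Step 5 (Wharton transposition at a ketone flanked by a quaternary carbon and the oxirane carbon; hydrazone formation may be too slow). The fallback sets out from 7 and comes back at 9. NaBH4, MeOH, −20 °C reduces the ketone to the 10-hydroxy epoxide F1 (either C10 epimer serves). 1,1′-Thiocarbonyldiimidazole, DMAP, toluene, 80 °C gives the thiocarbonylimidazolide F2. Bu3SnH, AIBN, toluene, 90 °C then generates the C10 radical, which opens the oxirane by C11–O scission; reduction of the alkoxy radical gives 9 (Barton-type deoxygenative epoxide fragmentation).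

Step 20 (ring-closing metathesis to a ten-membered ring onto a vinyl group on a fully substituted carbon). The fallback sets out from 30 and comes back at 34. Bu3SnH with Mo(CO)3(CNtBu)3 (cat.), THF, 55 °C adds tin α-selectively to the propargylic acetate to give the 5-stannyl alkene F3. I2, CH2Cl2, 0 °C gives the 5-iodo alkene F4. An intramolecular Heck reaction (Pd(OAc)2, Ag2CO3, DMF, 2 mM, 60 °C) follows: zerovalent palladium inserts into C5–I and adds to the terminal carbon of the C8 vinyl group, which becomes C6, and β-hydride elimination closes the ring as the 6E isomer of 32, F5. Here the two alkyne carbons become C5 and C16 and no ethylene is needed. F5 is taken through step 21 to 34.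

Step 21 (the proposed new oxidation; the face of attack at C7, the 5Z geometry and the tolerance of the oxirane are unproven). The fallback sets out from 32 and comes back at 34. PhSeCl, K2CO3, CH2Cl2, −78 °C effects phenylselenolactonisation, in which the carboxylate adds 5-exo and anti to the seleniranium ion on C6=C7, giving the 6-phenylseleno 19,7-lactone F6. H2O2, pyridine, CH2Cl2, 0 °C oxidises it to the allylic selenoxide F7, which undergoes [2,3]-sigmatropic shift to the C16 selenenate F8 with formation of C5=C6. The aqueous work-up cleaves F8 to 34.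

**Further compounds**
F1 | step 5 | 10-hydroxy epoxide from 7 (C10 epimers) | CC(=O)O[C@H]1C[C@@H]2O[C@]2(C)C(O)[C@@]1(C)CO[Si](C)(C)C(C)(C)C
F2 | step 5 | 10-O-thiocarbonylimidazolide of F1 | CC(=O)O[C@H]1C[C@@H]2O[C@]2(C)C(OC(=S)n3ccnc3)[C@@]1(C)CO[Si](C)(C)C(C)(C)C
F3 | step 20 | 5-(tributylstannyl) alkene from 30 | CC(=O)O[C@H]1C[C@@H]2O[C@]2(C)[C@H]([C@@H](OC(C)=O)[C@@](O)(C=C)[C@@H](C)C(=O)O)[C@@]1(C)[C@H](OC(C)=O)C[C@@H](OC(C)=O)C(=C)[Sn](CCCC)(CCCC)CCCC
F4 | step 20 | 5-iodo alkene from F3 | CC(=O)O[C@H]1C[C@@H]2O[C@]2(C)[C@H]([C@@H](OC(C)=O)[C@@](O)(C=C)[C@@H](C)C(=O)O)[C@@]1(C)[C@H](OC(C)=O)C[C@@H](OC(C)=O)C(I)=C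
F5 | step 20 | 6E isomer of 32 | CC(=O)O[C@H]1C[C@@H]2O[C@]2(C)[C@@H]2[C@@H](OC(C)=O)[C@](O)([C@@H](C)C(=O)O)/C=C/C(=C)[C@H](OC(C)=O)C[C@@H](OC(C)=O)[C@@]12C
F6 | step 21 | 6-phenylseleno 19,7-lactone with 5(16)-methylene | CC(=O)O[C@H]1C[C@@H]2O[C@]2(C)[C@@H]2[C@@H](OC(C)=O)[C@@]3(O)[C@H]([C@H]([Se]c4ccccc4)C(=C)[C@H](OC(C)=O)C[C@@H](OC(C)=O)[C@@]12C)OC(=O)[C@@H]3C
F7 | step 21 | selenoxide of F6 (selenium centre unassigned) | CC(=O)O[C@H]1C[C@@H]2O[C@]2(C)[C@@H]2[C@@H](OC(C)=O)[C@@]3(O)[C@H]([C@H]([Se](=O)c4ccccc4)C(=C)[C@H](OC(C)=O)C[C@@H](OC(C)=O)[C@@]12C)OC(=O)[C@@H]3C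
F8 | step 21 | 16-O-phenylselenenyl ester of 34 | CC(=O)O[C@H]1C[C@@H]2O[C@]2(C)[C@@H]2[C@@H](OC(C)=O)[C@@]3(O)[C@H](/C=C(/CO[Se]c4ccccc4)[C@H](OC(C)=O)C[C@@H](OC(C)=O)[C@@]12C)OC(=O)[C@@H]3C
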